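**Strategy.** The cycloheptane ring is closed last, between C6 (the methyl-bearing carbon) and C7 (the tertiary carbinol) of the cyclohepta[b]furan-2-one core. C7–OH, C6–Me and the C5 oxygen form an aldol pattern, so an open-chain vinyl ketone (C5) and α-keto Weinreb amide (C7), held in a turn by the preformed all-cis γ-lactone, are joined by a copper hydride reductive aldol cyclization. Conjugate reduction makes the (Z)-enolate at C6 regiospecifically, which avoids the competing five-membered aldol from C4, and the 7-enolendo-exo-trig closure sets the C6 and C7 stereocenters in one operation. Directed reduction at C5 and propenyl addition to the amide finish the target.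

Key step: step 14

Remark: locants C3 to C8a in the Why lines of steps 14 to 16 are those of the cyclohepta[b]furan-2-one core (O1, C2 lactone carbonyl, C3, C3a, C4 to C8, C8a); the carbinol carbon made in step 12 is carried as both epimers because step 13 oxidizes it.

Step 1
Reactants: 1 but-2-yn-1-ol; 2 vinylmagnesium chloride
Product: 5 4-ethenyl-3-methylfuran-2(5H)-one, via oxamagnesole chelate 3 (not isolated), via hydroxy dienoic acid 4 (not isolated)
Conditions: 2 (3.5 equiv), THF/toluene, 80 °C; then CO2, 0 °C; then 2 M HCl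
Reagents that add atoms: carbon dioxide, O=C=O
Why: Hydroxyl-directed anti-carbomagnesiation of the propargylic alkoxide puts the vinyl group on the carbon next to the CH2O group and magnesium on the methyl-bearing carbon inside a five-membered chelate, and carboxylation of this alkenyl Grignard reagent followed by acid lactonization of the (Z)-hydroxy acid should give the butenolide.

Step 2
Reactants: 5 4-ethenyl-3-methylfuran-2(5H)-one
Product: 7 4-(2-hydroxyethyl)-3-methylfuran-2(5H)-one, via alkylborane 6 (not isolated)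
Conditions: 9-BBN, THF, 0 °C to rt; then H2O2, NaOAc, H2O, 0 °C
Reagents that add atoms: hydrogen peroxide, OO
Why: Anti-Markovnikov hydroboration–oxidation of the terminal vinyl group with the bulky borane should give the primary alcohol while the tetrasubstituted, electron-poor ring alkene stays untouched.

Step 3
Reactants: 7 4-(2-hydroxyethyl)-3-methylfuran-2(5H)-one
Product: 8 3-methyl-2-(triisopropylsilyloxy)-4-[2-(triisopropylsilyloxy)ethyl]furan
Conditions: TIPSOTf (2.3 equiv), Et3N, CH2Cl2, 0 °C to rt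
Reagents that add atoms: triisopropylsilyl trifluoromethanesulfonate, CC(C)[Si](C(C)C)(C(C)C)OS(=O)(=O)C(F)(F)F
Why: Silyl triflate and amine silylate the primary alcohol and, by soft enolization at C5 of the butenolide, form the aromatic 2-silyloxyfuran.

Step 4
Reactants: 8 3-methyl-2-(triisopropylsilyloxy)-4-[2-(triisopropylsilyloxy)ethyl]furan; 9 (R)-2,2-dimethyl-1,3-dioxolane-4-carbaldehyde
Product: 10 (5R)-5-{(S)-[(4R)-2,2-dimethyl-1,3-dioxolan-4-yl](hydroxy)methyl}-3-methyl-4-[2-(triisopropylsilyloxy)ethyl]furan-2(5H)-one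
Conditions: BF3·OEt2, CH2Cl2, −78 °C; aq. NaHCO3
Reagents that add atoms: none
Why: Vinylogous Mukaiyama aldol addition at furan C5 through an open transition state, in which Felkin–Anh attack anti to the dioxolane oxygen sets the carbinol carbon and the usual syn (threo) preference of 2-silyloxyfurans sets furanone C5.

Step 5
Reactants: 10 (5R)-5-{(S)-[(4R)-2,2-dimethyl-1,3-dioxolan-4-yl](hydroxy)methyl}-3-methyl-4-[2-(triisopropylsilyloxy)ethyl]furan-2(5H)-one
Product: 11 (3R,4S,5R)-5-{(S)-[(4R)-2,2-dimethyl-1,3-dioxolan-4-yl](hydroxy)methyl}-3-methyl-4-[2-(triisopropylsilyloxy)ethyl]dihydrofuran-2(3H)-one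
Conditions: H2 (60 bar), 5% Rh/Al2O3, EtOAc, rt
Reagents that add atoms: none
Why: Heterogeneous catalytic hydrogenation should deliver both hydrogen atoms to the butenolide face opposite the bulky C5 side chain, which sets furanone C3 and C4 so that methyl, silyloxyethyl and the C5 substituent are all cis, and rhodium on alumina limits hydrogenolysis of the allylic C–O bond.

Step 6
Reactants: 11 (3R,4S,5R)-5-{(S)-[(4R)-2,2-dimethyl-1,3-dioxolan-4-yl](hydroxy)methyl}-3-methyl-4-[2-(triisopropylsilyloxy)ethyl]dihydrofuran-2(3H)-one; 12 angelic acid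
Product: 14 (S)-[(4R)-2,2-dimethyl-1,3-dioxolan-4-yl]{(2R,3S,4R)-4-methyl-5-oxo-3-[2-(triisopropylsilyloxy)ethyl]tetrahydrofuran-2-yl}methyl (Z)-2-methylbut-2-enoate, via mixed anhydride 13 (not isolated)
Conditions: 2,4,6-trichlorobenzoyl chloride, Et3N, toluene, rt; then 11, 80 °C
Reagents that add atoms: none
Why: Yamaguchi-type esterification of the only free hydroxyl through the mixed anhydride, run without a nucleophilic catalyst so that the (Z)-angelate should not isomerize to the tiglate.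

Step 7
Reactants: 14 (S)-[(4R)-2,2-dimethyl-1,3-dioxolan-4-yl]{(2R,3S,4R)-4-methyl-5-oxo-3-[2-(triisopropylsilyloxy)ethyl]tetrahydrofuran-2-yl}methyl (Z)-2-methylbut-2-enoate
Product: 15 (1R,2R)-2,3-dihydroxy-1-{(2R,3S,4R)-4-methyl-5-oxo-3-[2-(triisopropylsilyloxy)ethyl]tetrahydrofuran-2-yl}propyl (Z)-2-methylbut-2-enoate
Conditions: AcOH/H2O (4:1), 40 °C
Reagents that add atoms: none
Why: Mild acid hydrolysis of the terminal isopropylidene acetal, under which the primary triisopropylsilyl ether, the lactone and the angelate should survive.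

Step 8
Reactants: 15 (1R,2R)-2,3-dihydroxy-1-{(2R,3S,4R)-4-methyl-5-oxo-3-[2-(triisopropylsilyloxy)ethyl]tetrahydrofuran-2-yl}propyl (Z)-2-methylbut-2-enoate
Product: 17 (2S,3R)-2-hydroxy-3-{[(Z)-2-methylbut-2-enoyl]oxy}-3-{(2R,3S,4R)-4-methyl-5-oxo-3-[2-(triisopropylsilyloxy)ethyl]tetrahydrofuran-2-yl}propanoic acid, via hydroxy aldehyde 16 (not isolated)
Conditions: TEMPO (cat.), NaClO2, NaOCl (cat.), MeCN/pH 6.7 phosphate buffer, 35 °C
Reagents that add atoms: sodium chlorite, [Na+].[O-]Cl=O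
Why: Oxoammonium-catalyzed oxidation is selective for the primary alcohol, and the aldehyde is oxidized on by chlorite (Pinnick type) to the α-hydroxy acid.

Step 9
Reactants: 17 (2S,3R)-2-hydroxy-3-{[(Z)-2-methylbut-2-enoyl]oxy}-3-{(2R,3S,4R)-4-methyl-5-oxo-3-[2-(triisopropylsilyloxy)ethyl]tetrahydrofuran-2-yl}propanoic acid; 18 N,O-dimethylhydroxylamine hydrochloride
Product: 19 (1R,2S)-2-hydroxy-3-[methoxy(methyl)amino]-1-{(2R,3S,4R)-4-methyl-5-oxo-3-[2-(triisopropylsilyloxy)ethyl]tetrahydrofuran-2-yl}-3-oxopropyl (Z)-2-methylbut-2-enoate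
Conditions: EDC·HCl, HOBt, N-methylmorpholine, CH2Cl2, 0 °C to rt
Reagents that add atoms: none
Why: Carbodiimide/HOBt amide coupling to the Weinreb amide, which an α-hydroxy acid should undergo without hydroxyl protection.

Step 10
Reactants: 19 (1R,2S)-2-hydroxy-3-[methoxy(methyl)amino]-1-{(2R,3S,4R)-4-methyl-5-oxo-3-[2-(triisopropylsilyloxy)ethyl]tetrahydrofuran-2-yl}-3-oxopropyl (Z)-2-methylbut-2-enoate
Product: 20 (1R,2S)-2-hydroxy-1-[(2R,3S,4R)-3-(2-hydroxyethyl)-4-methyl-5-oxotetrahydrofuran-2-yl]-3-[methoxy(methyl)amino]-3-oxopropyl (Z)-2-methylbut-2-enoate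
Conditions: HF·pyridine, pyridine, THF, 0 °C to rt
Reagents that add atoms: none
Why: Fluoride desilylation of the primary silyl ether under buffered acidic conditions, which should leave the esters and the amide untouched and avoid acyl migration.

Step 11
Reactants: 20 (1R,2S)-2-hydroxy-1-[(2R,3S,4R)-3-(2-hydroxyethyl)-4-methyl-5-oxotetrahydrofuran-2-yl]-3-[methoxy(methyl)amino]-3-oxopropyl (Z)-2-methylbut-2-enoate
Product: 21 (1R,2S)-2-hydroxy-3-[methoxy(methyl)amino]-1-[(2R,3S,4R)-4-methyl-5-oxo-3-(2-oxoethyl)tetrahydrofuran-2-yl]-3-oxopropyl (Z)-2-methylbut-2-enoate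
Conditions: TEMPO (cat.), PhI(OAc)2, CH2Cl2, rt
Reagents that add atoms: none
Why: TEMPO/PhI(OAc)2 oxidation should convert the primary alcohol to the aldehyde much faster than the hindered secondary α-hydroxy amide.

Step 12
Reactants: 21 (1R,2S)-2-hydroxy-3-[methoxy(methyl)amino]-1-[(2R,3S,4R)-4-methyl-5-oxo-3-(2-oxoethyl)tetrahydrofuran-2-yl]-3-oxopropyl (Z)-2-methylbut-2-enoate; 22 bromoethene
Product: 23 (1R,2S)-2-hydroxy-1-[(2R,3S,4R)-3-(2-hydroxybut-3-en-1-yl)-4-methyl-5-oxotetrahydrofuran-2-yl]-3-[methoxy(methyl)amino]-3-oxopropyl (Z)-2-methylbut-2-enoate (both epimers at the butenyl carbinol)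
Conditions: CrCl2, NiCl2 (cat.), DMF, rt
Reagents that add atoms: none
Why: Nozaki–Hiyama–Kishi vinylation adds the alkenylchromium reagent only to the aldehyde in the presence of lactone, ester, amide and free hydroxyl; the new carbinol center is not controlled and is removed in step 13.

Step 13
Reactants: 23 (1R,2S)-2-hydroxy-1-[(2R,3S,4R)-3-(2-hydroxybut-3-en-1-yl)-4-methyl-5-oxotetrahydrofuran-2-yl]-3-[methoxy(methyl)amino]-3-oxopropyl (Z)-2-methylbut-2-enoate
Product: 24 (S)-3-[methoxy(methyl)amino]-1-[(2R,3S,4R)-4-methyl-5-oxo-3-(2-oxobut-3-en-1-yl)tetrahydrofuran-2-yl]-2,3-dioxopropyl (Z)-2-methylbut-2-enoate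
Conditions: Dess–Martin periodinane, CH2Cl2, 0 °C to rt; crude product used at once
Reagents that add atoms: none
Why: Dess–Martin oxidation should convert both secondary alcohols, the allylic one to the vinyl ketone and the α-hydroxy amide to the α-keto amide, under non-basic conditions that do not epimerize the angelate-bearing carbon.

Step 14
Reactants: 24 (S)-3-[methoxy(methyl)amino]-1-[(2R,3S,4R)-4-methyl-5-oxo-3-(2-oxobut-3-en-1-yl)tetrahydrofuran-2-yl]-2,3-dioxopropyl (Z)-2-methylbut-2-enoate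
Product: 26 (3R,3aS,6R,7S,8S,8aR)-7-hydroxy-7-[methoxy(methyl)carbamoyl]-3,6-dimethyl-2,5-dioxooctahydro-2H-cyclohepta[b]furan-8-yl (Z)-2-methylbut-2-enoate, via copper enolate 25 (not isolated)
Conditions: [(Ph3P)CuH]6 (0.2 equiv, 1.2 equiv hydride), toluene, −40 °C to −20 °C; aq. NH4Cl
Reagents that add atoms: none
Why: Copper hydride adds to the terminal carbon of the s-cis vinyl ketone and gives the (Z)-copper enolate 25 regiospecifically, which attacks the ketone carbonyl of the α-keto amide through a chelated chair-like Zimmerman–Traxler transition state. The closest known reaction type is the copper hydride reductive aldol cyclization of keto-enones. The seven-membered carbocycle closes in the 7-enolendo-exo-trig mode. The C6 stereocenter is controlled by the (Z)-enolate geometry in the closed transition state, which places the C6 methyl cis to the C7 hydroxyl, and the C7 stereocenter is controlled by the adjacent C8 center, whose non-chelating ester C–O bond lies anti to the reacting carbonyl so that the tether can bring C6 to only one face and the new hydroxyl ends up trans to the C8 ester. The step needs hydride delivery to the vinyl ketone and not to the keto amide or the angelate, closure from C6 and not from C4, and attack on the ketone and not the amide carbonyl; the much faster conjugate reduction of an unsubstituted enone, the fixed position of the enolate and the higher electrophilicity of the ketone should secure these, and the cis-disubstituted lactone holds the two chain ends close.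

Step 15
Reactants: 26 (3R,3aS,6R,7S,8S,8aR)-7-hydroxy-7-[methoxy(methyl)carbamoyl]-3,6-dimethyl-2,5-dioxooctahydro-2H-cyclohepta[b]furan-8-yl (Z)-2-methylbut-2-enoate
Product: 27 (3R,3aS,5R,6S,7S,8S,8aR)-5,7-dihydroxy-7-[methoxy(methyl)carbamoyl]-3,6-dimethyl-2-oxooctahydro-2H-cyclohepta[b]furan-8-yl (Z)-2-methylbut-2-enoate
Conditions: Me4NBH(OAc)3, MeCN/AcOH, −35 °C
Reagents that add atoms: none
Why: Evans–Saksena reduction, in which the C7 hydroxyl binds the triacetoxyborohydride and delivers hydride to the C5 ketone from its own face, should give the 1,3-anti diol with the C5 hydroxyl trans to the C7 hydroxyl.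

Step 16
Reactants: 27 (3R,3aS,5R,6S,7S,8S,8aR)-5,7-dihydroxy-7-[methoxy(methyl)carbamoyl]-3,6-dimethyl-2-oxooctahydro-2H-cyclohepta[b]furan-8-yl (Z)-2-methylbut-2-enoate; 28 (E)-1-bromoprop-1-ene
Product: 31 (3R,3aS,5R,6S,7S,8S,8aR)-7-[(E)-but-2-enoyl]-5,7-dihydroxy-3,6-dimethyl-2-oxooctahydro-2H-cyclohepta[b]furan-8-yl (Z)-2-methylbut-2-enoate, via propenyllithium 29 (not isolated), via propenylmagnesium bromide 30 (not isolated)
Conditions: 28, t-BuLi, Et2O, −78 °C; MgBr2·OEt2; then 27 (0.2 equiv relative to 28), THF, −78 °C to −30 °C; aq. NH4Cl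
Reagents that add atoms: none
Why: Weinreb ketone synthesis, in which the (E)-alkenyl Grignard reagent (E geometry retained through Li–Br exchange and transmetalation) adds once to the N-methoxy-N-methylamide through a stable magnesium chelate after deprotonating the two hydroxyls, while low temperature should keep the lactone and the angelate intact.

**Compound list**

1 | but-2-yn-1-ol | CC#CCO | starting material
2 | vinylmagnesium chloride | C=C[Mg]Cl | starting material
3 | 4-ethenyl-3-methyl-2,5-dihydro-1,2-oxamagnesole (oxamagnesole chelate) | CC1=C(C=C)CO[Mg]1 | intermediate (not isolated)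
4 | (2Z)-3-(hydroxymethyl)-2-methylpenta-2,4-dienoic acid | OC(=O)/C(C)=C(\CO)C=C | intermediate (not isolated)
5 | 4-ethenyl-3-methylfuran-2(5H)-one | CC1=C(C=C)COC1=O | intermediate
6 | 4-[2-(9-borabicyclo[3.3.1]nonan-9-yl)ethyl]-3-methylfuran-2(5H)-one | CC1=C(CCB2C3CCCC2CCC3)COC1=O | intermediate (not isolated)
7 | 4-(2-hydroxyethyl)-3-methylfuran-2(5H)-one | CC1=C(CCO)COC1=O | intermediate
8 | 3-methyl-2-(triisopropylsilyloxy)-4-[2-(triisopropylsilyloxy)ethyl]furan | Cc1c(O[Si](C(C)C)(C(C)C)C(C)C)occ1CCO[Si](C(C)C)(C(C)C)C(C)C | intermediate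
9 | (R)-2,2-dimethyl-1,3-dioxolane-4-carbaldehyde (2,3-O-isopropylidene-D-glyceraldehyde) | O=C[C@H]1COC(C)(C)O1 | starting material
10 | (5R)-5-{(S)-[(4R)-2,2-dimethyl-1,3-dioxolan-4-yl](hydroxy)methyl}-3-methyl-4-[2-(triisopropylsilyloxy)ethyl]furan-2(5H)-one | CC1(C)OC[C@@H](O1)[C@@H](O)[C@@H]2OC(=O)C(C)=C2CCO[Si](C(C)C)(C(C)C)C(C)C | intermediate
11 | (3R,4S,5R)-5-{(S)-[(4R)-2,2-dimethyl-1,3-dioxolan-4-yl](hydroxy)methyl}-3-methyl-4-[2-(triisopropylsilyloxy)ethyl]dihydrofuran-2(3H)-one | CC1(C)OC[C@@H](O1)[C@@H](O)[C@@H]2OC(=O)[C@H](C)[C@@H]2CCO[Si](C(C)C)(C(C)C)C(C)C | intermediate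
12 | angelic acid, (Z)-2-methylbut-2-enoic acid | C/C=C(/C)C(=O)O | starting material
13 | (Z)-2-methylbut-2-enoic 2,4,6-trichlorobenzoic anhydride | C/C=C(/C)C(=O)OC(=O)c1c(Cl)cc(Cl)cc1Cl | intermediate (not isolated)
14 | (S)-[(4R)-2,2-dimethyl-1,3-dioxolan-4-yl]{(2R,3S,4R)-4-methyl-5-oxo-3-[2-(triisopropylsilyloxy)ethyl]tetrahydrofuran-2-yl}methyl (Z)-2-methylbut-2-enoate | CC1(C)OC[C@@H](O1)[C@@H](OC(=O)/C(C)=C\C)[C@@H]2OC(=O)[C@H](C)[C@@H]2CCO[Si](C(C)C)(C(C)C)C(C)C | intermediate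
15 | (1R,2R)-2,3-dihydroxy-1-{(2R,3S,4R)-4-methyl-5-oxo-3-[2-(triisopropylsilyloxy)ethyl]tetrahydrofuran-2-yl}propyl (Z)-2-methylbut-2-enoate | OC[C@@H](O)[C@@H](OC(=O)/C(C)=C\C)[C@@H]1OC(=O)[C@H](C)[C@@H]1CCO[Si](C(C)C)(C(C)C)C(C)C | intermediate
16 | (1R,2S)-2-hydroxy-1-{(2R,3S,4R)-4-methyl-5-oxo-3-[2-(triisopropylsilyloxy)ethyl]tetrahydrofuran-2-yl}-3-oxopropyl (Z)-2-methylbut-2-enoate | O=C[C@@H](O)[C@@H](OC(=O)/C(C)=C\C)[C@@H]1OC(=O)[C@H](C)[C@@H]1CCO[Si](C(C)C)(C(C)C)C(C)C | intermediate (not isolated)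
17 | (2S,3R)-2-hydroxy-3-{[(Z)-2-methylbut-2-enoyl]oxy}-3-{(2R,3S,4R)-4-methyl-5-oxo-3-[2-(triisopropylsilyloxy)ethyl]tetrahydrofuran-2-yl}propanoic acid | OC(=O)[C@@H](O)[C@@H](OC(=O)/C(C)=C\C)[C@@H]1OC(=O)[C@H](C)[C@@H]1CCO[Si](C(C)C)(C(C)C)C(C)C | intermediate
18 | N,O-dimethylhydroxylamine hydrochloride | CNOC.Cl | starting material
19 | (1R,2S)-2-hydroxy-3-[methoxy(methyl)amino]-1-{(2R,3S,4R)-4-methyl-5-oxo-3-[2-(triisopropylsilyloxy)ethyl]tetrahydrofuran-2-yl}-3-oxopropyl (Z)-2-methylbut-2-enoate | CON(C)C(=O)[C@@H](O)[C@@H](OC(=O)/C(C)=C\C)[C@@H]1OC(=O)[C@H](C)[C@@H]1CCO[Si](C(C)C)(C(C)C)C(C)C | intermediate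
20 | (1R,2S)-2-hydroxy-1-[(2R,3S,4R)-3-(2-hydroxyethyl)-4-methyl-5-oxotetrahydrofuran-2-yl]-3-[methoxy(methyl)amino]-3-oxopropyl (Z)-2-methylbut-2-enoate | CON(C)C(=O)[C@@H](O)[C@@H](OC(=O)/C(C)=C\C)[C@@H]1OC(=O)[C@H](C)[C@@H]1CCO | intermediate
21 | (1R,2S)-2-hydroxy-3-[methoxy(methyl)amino]-1-[(2R,3S,4R)-4-methyl-5-oxo-3-(2-oxoethyl)tetrahydrofuran-2-yl]-3-oxopropyl (Z)-2-methylbut-2-enoate | CON(C)C(=O)[C@@H](O)[C@@H](OC(=O)/C(C)=C\C)[C@@H]1OC(=O)[C@H](C)[C@@H]1CC=O | intermediate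
22 | bromoethene (vinyl bromide) | C=CBr | starting material
23 | (1R,2S)-2-hydroxy-1-[(2R,3S,4R)-3-(2-hydroxybut-3-en-1-yl)-4-methyl-5-oxotetrahydrofuran-2-yl]-3-[methoxy(methyl)amino]-3-oxopropyl (Z)-2-methylbut-2-enoate, both epimers at the butenyl carbinol | CON(C)C(=O)[C@@H](O)[C@@H](OC(=O)/C(C)=C\C)[C@@H]1OC(=O)[C@H](C)[C@@H]1CC(O)C=C | intermediate
24 | (S)-3-[methoxy(methyl)amino]-1-[(2R,3S,4R)-4-methyl-5-oxo-3-(2-oxobut-3-en-1-yl)tetrahydrofuran-2-yl]-2,3-dioxopropyl (Z)-2-methylbut-2-enoate | CON(C)C(=O)C(=O)[C@@H](OC(=O)/C(C)=C\C)[C@@H]1OC(=O)[C@H](C)[C@@H]1CC(=O)C=C | intermediate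
25 | copper (Z)-enolate of 24, formed at the butenone unit (phosphine ligands not drawn) | CON(C)C(=O)C(=O)[C@@H](OC(=O)/C(C)=C\C)[C@@H]1OC(=O)[C@H](C)[C@@H]1C/C(O[Cu])=C/C | intermediate (not isolated)
26 | (3R,3aS,6R,7S,8S,8aR)-7-hydroxy-7-[methoxy(methyl)carbamoyl]-3,6-dimethyl-2,5-dioxooctahydro-2H-cyclohepta[b]furan-8-yl (Z)-2-methylbut-2-enoate | C/C=C(/C)C(=O)O[C@H]1[C@@H]2OC(=O)[C@H](C)[C@@H]2CC(=O)[C@H](C)[C@@]1(O)C(=O)N(C)OC | intermediate
27 | (3R,3aS,5R,6S,7S,8S,8aR)-5,7-dihydroxy-7-[methoxy(methyl)carbamoyl]-3,6-dimethyl-2-oxooctahydro-2H-cyclohepta[b]furan-8-yl (Z)-2-methylbut-2-enoate | C/C=C(/C)C(=O)O[C@H]1[C@@H]2OC(=O)[C@H](C)[C@@H]2C[C@@H](O)[C@H](C)[C@@]1(O)C(=O)N(C)OC | intermediate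
28 | (E)-1-bromoprop-1-ene | C/C=C/Br | starting material
29 | (E)-prop-1-enyllithium | C/C=C/[Li] | intermediate (not isolated)
30 | (E)-prop-1-enylmagnesium bromide | C/C=C/[Mg]Br | intermediate (not isolated)
31 | (3R,3aS,5R,6S,7S,8S,8aR)-7-[(E)-but-2-enoyl]-5,7-dihydroxy-3,6-dimethyl-2-oxooctahydro-2H-cyclohepta[b]furan-8-yl (Z)-2-methylbut-2-enoate (CNP0183494.1) | C/C=C(/C)C(=O)O[C@H]1[C@@H]2OC(=O)[C@H](C)[C@@H]2C[C@@H](O)[C@H](C)[C@@]1(O)C(=O)/C=C/C | target

**Step count and risks**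

Total step count: 16. Longest linear sequence: 16 steps (from but-2-yn-1-ol).

Steps most likely to fail:

1. Step 14. Hydride may be transferred to the very electrophilic keto amide carbonyl in competition with conjugate reduction, the enolate may deprotonate the acidic angelate-bearing carbon, or the ring may close on the wrong face of the C7 ketone. Fallback, setting out from 24: 1,4-hydrosilylation of the vinyl ketone (Et3SiH, cat. RhCl(PPh3)3, THF, rt) would give the isolable (S)-3-[methoxy(methyl)amino]-1-{(2R,3S,4R)-4-methyl-5-oxo-3-[(2Z)-2-(triethylsilyloxy)but-2-en-1-yl]tetrahydrofuran-2-yl}-2,3-dioxopropyl (Z)-2-methylbut-2-enoate F1. An intramolecular Mukaiyama aldol reaction promoted by MgBr2·OEt2 in CH2Cl2 at −78 °C, in which magnesium binds the two carbonyl groups of the keto amide and no hydride is present, would close the same bond through a differently organized transition state. Dilute acid work-up would bring the route back at 26.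

2. Step 16. The excess Grignard reagent may attack the lactone or the angelate, the magnesium alkoxides may trigger acyl migration of the angelate, or the base may epimerize C3. Fallback, setting out from 27: Cp2Zr(H)Cl in THF at rt would reduce only the N-methoxy-N-methylamide and give (3R,3aS,5R,6S,7S,8S,8aR)-7-formyl-5,7-dihydroxy-3,6-dimethyl-2-oxooctahydro-2H-cyclohepta[b]furan-8-yl (Z)-2-methylbut-2-enoate F2. Nozaki–Hiyama–Kishi coupling of this aldehyde with (E)-1-bromoprop-1-ene 28 (CrCl2, cat. NiCl2, DMF, rt) would give (3R,3aS,5R,6S,7R,8S,8aR)-5,7-dihydroxy-7-[(E)-1-hydroxybut-2-en-1-yl]-3,6-dimethyl-2-oxooctahydro-2H-cyclohepta[b]furan-8-yl (Z)-2-methylbut-2-enoate F3 as a mixture of carbinol epimers. MnO2 in CH2Cl2 would oxidize only this allylic alcohol and bring the route back at 31.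

3. Step 5. The tetrasubstituted alkene may reduce slowly, the free hydroxyl may anchor on the metal surface and steer hydrogen to the wrong face, or the allylic C–O bond may undergo hydrogenolysis. Fallback, setting out from 10: silylation (TESCl, imidazole, DMF, rt) would give (5R)-5-{(S)-[(4R)-2,2-dimethyl-1,3-dioxolan-4-yl](triethylsilyloxy)methyl}-3-methyl-4-[2-(triisopropylsilyloxy)ethyl]furan-2(5H)-one F4, which removes the anchoring group and enlarges the shielding side chain. Hydrogenation (H2, 60 bar, 5% Rh/Al2O3, EtOAc) would then give (3R,4S,5R)-5-{(S)-[(4R)-2,2-dimethyl-1,3-dioxolan-4-yl](triethylsilyloxy)methyl}-3-methyl-4-[2-(triisopropylsilyloxy)ethyl]dihydrofuran-2(3H)-one F5. AcOH/THF/H2O at rt would cleave only the triethylsilyl ether and bring the route back at 11.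

**Further compounds**

F1 | step 14 | (S)-3-[methoxy(methyl)amino]-1-{(2R,3S,4R)-4-methyl-5-oxo-3-[(2Z)-2-(triethylsilyloxy)but-2-en-1-yl]tetrahydrofuran-2-yl}-2,3-dioxopropyl (Z)-2-methylbut-2-enoate | CON(C)C(=O)C(=O)[C@@H](OC(=O)/C(C)=C\C)[C@@H]1OC(=O)[C@H](C)[C@@H]1C/C(O[Si](CC)(CC)CC)=C/C
F2 | step 16 | (3R,3aS,5R,6S,7S,8S,8aR)-7-formyl-5,7-dihydroxy-3,6-dimethyl-2-oxooctahydro-2H-cyclohepta[b]furan-8-yl (Z)-2-methylbut-2-enoate | C/C=C(/C)C(=O)O[C@H]1[C@@H]2OC(=O)[C@H](C)[C@@H]2C[C@@H](O)[C@H](C)[C@@]1(O)C=O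
F3 | step 16 | (3R,3aS,5R,6S,7R,8S,8aR)-5,7-dihydroxy-7-[(E)-1-hydroxybut-2-en-1-yl]-3,6-dimethyl-2-oxooctahydro-2H-cyclohepta[b]furan-8-yl (Z)-2-methylbut-2-enoate, both carbinol epimers | C/C=C(/C)C(=O)O[C@H]1[C@@H]2OC(=O)[C@H](C)[C@@H]2C[C@@H](O)[C@H](C)[C@@]1(O)C(O)/C=C/C
F4 | step 5 | (5R)-5-{(S)-[(4R)-2,2-dimethyl-1,3-dioxolan-4-yl](triethylsilyloxy)methyl}-3-methyl-4-[2-(triisopropylsilyloxy)ethyl]furan-2(5H)-one | CC1(C)OC[C@@H](O1)[C@@H](O[Si](CC)(CC)CC)[C@@H]2OC(=O)C(C)=C2CCO[Si](C(C)C)(C(C)C)C(C)C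
F5 | step 5 | (3R,4S,5R)-5-{(S)-[(4R)-2,2-dimethyl-1,3-dioxolan-4-yl](triethylsilyloxy)methyl}-3-methyl-4-[2-(triisopropylsilyloxy)ethyl]dihydrofuran-2(3H)-one | CC1(C)OC[C@@H](O1)[C@@H](O[Si](CC)(CC)CC)[C@@H]2OC(=O)[C@H](C)[C@@H]2CCO[Si](C(C)C)(C(C)C)C(C)C
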